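The violet run cannot have stopped for want of partner: target levelled at 37.9% of the starting material charged (mean of the last two readings), with 92.4% of the partner charge still present. The meeting on the blue run opened with that point, and had this before it.

| flask | starting material | partner | time |
|---|---|---|---|
| red | 0.400 M | 1.20 M |  |
| violet | 0.200 M | 1.00 M |  |
| grey | 0.400 M | 1.80 M |  |
| blue | 0.130 M | 0.400 M | 12 min |

| run | time / min | [target] / M |
|---|---|---|
| red run | 1.5 | 0.0579 |
| red run | 3.0 | 0.1037 |
| red run | 4.5 | 0.1380 |
| red run | 6.0 | 0.1590 |
| red run | 7.5 | 0.1725 |
| red run | 9.0 | 0.1821 |
| red run | 10 | 0.1857 |
| red run | 12 | 0.1882 |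
| violet run | 1.5 | 0.0220 |
| violet run | 3.0 | 0.0398 |
| violet run | 4.5 | 0.0527 |
| violet run | 6.0 | 0.0634 |
| violet run | 7.5 | 0.0718 |
| violet run | 9.0 | 0.0683 |
| violet run | 10 | 0.0767 |
| violet run | 12 | 0.0747 |
| grey run | 1.5 | 0.0895 |
| grey run | 3.0 | 0.1549 |
| grey run | 4.5 | 0.1986 |
| grey run | 6.0 | 0.2195 |
| grey run | 7.5 | 0.2288 |
| grey run | 9.0 | 0.2379 |
| grey run | 10 | 0.2412 |
| grey run | 12 | 0.2398 |

(each reading ± 0.002 M)

- reaction order in [starting material] at the outset, round the charge of the red run, defined at two percent of the starting material turned into target (one fixed amount of target, the same in the runs compared)
- reaction order in [partner] at the outset, round the charge of the red run, defined at two percent of the starting material turned into target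
- target in the blue run at 12 min, as a share of the starting material charged

- Overall: starting material + partner -> target.
- Constant volume, constant temperature.
- "The second partner" is partner.
- An order is taken over about fifteen percent of the charge, up and down.

I, taking the minutes, proposed counting turnovers. If the starting material not found as target at the level counts as lost, violet made 0.609 of target per unit lost. Dividing that by the run's mean partner gives the split, target made per starting material lost and per molar of partner (a selectivity factor), 0.633 M⁻¹.

A colleague objected that red reads higher, 0.803 M⁻¹. I answered that violet's partner charge is lower than red's, toward blue's, and kept violet.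

At blue's partner the split gives 0.253 of target per unit lost, so the finished share is 20.2%. Blue may not finish, though. Violet's first reading, 29.1% of its level, gives a clock of 0.229 min⁻¹, of which 0.142 min⁻¹ is loss. Rescaled to blue, that clock has run 88.2% of the way by 12 min, so my reckoning was 17.8%.

The forecaster differed, putting blue lower, at 16%, with orders of 1.1 in starting material and 1.1 in partner, and holding that “something else stops the reaction”.

The simulation gives 17.4% for blue, with orders of 1.1 and 1.0, and the forecast stands within its margins.

    starting material ⇌ intermediate, settled at all times (0.2390)
    intermediate + partner → target (0.4638 M⁻¹ min⁻¹)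
    starting material + partner + target → 2 target (0.5958 M⁻² min⁻¹)
    starting material → decomposed substrate (0.1908 min⁻¹)

At blue's partner the split means 3.95 units lost per unit of target, so beside the 17.4% of target it estimates about 68.6% of the charge lost. The loss of starting material to decomposed substrate costs the blue run target. With that loss taken away, target at 12 min rises from 17.4% to 36.6%.

The data are calculated with made-up constants; noise was put on by code.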